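Start from the constants, and there are two to be had from the one earlier run, the west flask, for the three new flasks below.

all flasks: substrate 10 mM

| charge | free catalyst | impurity | remark | time |
|---|---|---|---|---|
| west | 0.50 mM | 0.074 mM | run made earlier |  |
| winter | 4.5 mM | 0.11 mM |  | 2.5 d |
| dawn | 0.50 mM | 0.11 mM |  | 2.5 d |
| midnight | 1.5 mM | 0.11 mM |  | 2.5 d |

west run (percent of the substrate charged)

| time / h | target / % | isomer of the product / % | substrate / % | intermediate / % |
|---|---|---|---|---|
| 3.00 | 1.5 | 0 | 48.0 | 51.9 |
| 6.00 | 2.2 | 0.6 | 22.2 | 75.4 |
| 10.0 | 5.0 | 0 | 8.3 | 86.0 |
| 12.0 | 7.9 | 0 | 5.4 | 88.4 |
| 15.0 | 9.8 | 1.2 | 1.6 | 88.6 |
| 20.0 | 13.3 | 1.8 | 1.3 | 84.8 |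

(scatter of a reading: 0.5 percentage points)

- no earlier run changes the charge of free catalyst; that part of a forecast is a guess
- no earlier run changes the charge of impurity; that part of a forecast is a guess

- which of these there is most of at the end, counted by the substrate in it, winter (substrate / intermediate / target / isomer of the product)
- which of these there is most of at the end, counted by the substrate in it, dawn (substrate / intermediate / target / isomer of the product)
- which of these there is most of at the end, counted by the substrate in it, midnight (substrate / intermediate / target / isomer of the product)
- how much there is at the end of the one of these that leads, in percent of the substrate charged: winter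
- how much there is at the end of the one of these that leads, in percent of the substrate charged: dawn
- how much there is at the end of the one of these that leads, in percent of the substrate charged: midnight

In the west flask the substrate falls to 48.0% at 3.00 h, so its first-order constant k reads 0.245 h⁻¹, and intermediate is born on average a lag 1/k = 4.09 h after the start. Now work with the fraction left, not the fraction made. At 20.0 h the intermediate is f = 84.9% of the three things downstream of the substrate, after a working time of 15.9 h. Call L = ln(1/f) = 0.164 the log loss, the natural logarithm of one over the fraction of intermediate left.

The bench rule is catalyst times time: if the intermediate decays pseudo-first-order, L grows in proportion to the free catalyst charged and to the working time. No earlier run changes the catalyst charge, so that part is my guess. It leaves 56.2% of the intermediate in the dawn flask, 17.8% in the midnight flask and 0.562% in the winter flask. I commit to intermediate leading at dawn, where it keeps more than the rest; for midnight and winter the rule does not split the remainder between target and isomer of the product.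

Its border is the ratio of impurity to catalyst. That ratio is 14.8% in the west flask, and L carries it. If impurity takes catalyst one for one, which is also a guess, the catalyst at work falls short of the charge by that share, and the rule stands as long as the share stays near the west value. The dawn flask has 22.0%, more than the west flask, so I expect its intermediate above my figure.

The forecast gives isomer of the product at 92% (78% to 99%) for winter, intermediate at 56% (47% to 66%) for dawn, and isomer of the product at 62% (44% to 77%) for midnight. Its stated ground: “I assume all steps scale with catalyst and the impurity has a minor effect”.

The flasks give target at 71.6% in winter, intermediate at 61.9% at dawn, and target at 63.2% at midnight. In the dawn flask 22.0% of the catalyst charged ends as spent catalyst, and its intermediate stands higher than my reckoned figure.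

    substrate → intermediate (k = 0.250 h⁻¹)
    free catalyst + impurity → spent catalyst (k = 1.20 × 10⁵ M⁻¹ h⁻¹)
    free catalyst + intermediate → free catalyst + target (k = 22.0 M⁻¹ h⁻¹)
    target ⇌ isomer of the product (K = 1.40, k = 0.00850 h⁻¹)

Take a neighbour of the winter flask charged with 1.8 mM of free catalyst. The log loss, scaled by catalyst and working time, leaves 12.6% of the intermediate, and that flask ends with 12.6%.

The numbers in the tables were computed with constants of no real substance, and the scatter is random.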